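All runs were generated by integration with made-up constants.

In 69 s the alpha run uses up 144 mM of substrate and the beta run 93.6 mM, although the alpha run was charged with twice the substrate, so the rate does not keep pace with the charge, and I want the top it bends towards.

| flask | substrate | free catalyst | time |
|---|---|---|---|
| beta | 200 mM | 1.00 mM |  |
| gamma | 120 mM | 1.00 mM |  |
| alpha | 400 mM | 1.00 mM |  |
| zeta | 200 mM | 1.50 mM |  |
| eta | 920 mM | 1.00 mM | 69 s |

| run | time / s | [substrate] / mM |
|---|---|---|
| beta run | 9.9 | 183.9 |
| beta run | 20 | 168.1 |
| beta run | 30 | 152.4 |
| beta run | 39 | 139.6 |
| beta run | 49 | 126.1 |
| beta run | 59 | 116.9 |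
| beta run | 69 | 106.4 |
| gamma run | 9.9 | 108.6 |
| gamma run | 20 | 99.8 |
| gamma run | 30 | 94.4 |
| gamma run | 39 | 86.2 |
| gamma run | 49 | 79.1 |
| gamma run | 59 | 72.2 |
| gamma run | 69 | 67.3 |
| alpha run | 9.9 | 380.3 |
| alpha run | 20 | 357.1 |
| alpha run | 30 | 336.6 |
| alpha run | 39 | 315.1 |
| alpha run | 49 | 294.7 |
| alpha run | 59 | 274.8 |
| alpha run | 69 | 255.8 |
| zeta run | 9.9 | 175.7 |
| zeta run | 20 | 155.4 |
| zeta run | 30 | 133.7 |
| zeta run | 39 | 120.4 |
| zeta run | 49 | 107.7 |
| zeta run | 59 | 95.4 |
| zeta run | 69 | 84.8 |

(readings scatter by 1 mM)

- Overall: substrate -> product, with free catalyst as catalyst.
- Constant volume, constant temperature.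
- The analysis sees a species whether free or bound.
- An order is taken over about fifteen percent of the charge, up and down.

- apparent order in [substrate] of the starting rate, round the charge of the beta run (the rate where two percent of its substrate have turned into product) (one fixed amount of product, the same in the runs compared)
- apparent order in [free catalyst] of the starting rate, round the charge of the beta run (the rate where two percent of its substrate have turned into product)
- the gamma run starts with 80.0 mM less of substrate than the beta run, and with no product. Compared where both hold the same amount of substrate, once fifteen percent of what the gamma run was charged with has turned into product, is the gamma run faster, slower or alike (within a tenth)?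
- substrate in the eta run at 69 s, as a share of the substrate charged
- which of these the readings show (the catalyst dies by itself / the catalyst dies in pairs / nothing beyond the main steps / a little impurity takes part of the catalyst at once / the catalyst rests as a dimer / the product ties up the catalyst)

I call that top the ceiling rate: the rate that a charge of 1.00 mM free catalyst approaches as substrate climbs (the usual Vmax). Below it stands the crossing, the substrate at which the rate is 0.5 of the ceiling and control passes from substrate to catalyst. My rule is:

rate = ceiling × [substrate] squared / ([substrate] squared + crossing squared)

Integrated over a run, it reads: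

ceiling × time = substrate used + crossing squared × (inverse of [substrate] − inverse of its charge)

The last readings of the alpha and beta runs give two such equations, and these yield:

crossing = 130 mM

ceiling = 2.44 mM s⁻¹

The gamma run, unused so far, tests the squared form. My rule brings the gamma run to its last reading in 67.0 s, and the reading stands at 69 s. A plain hyperbola fitted the same way, with half-rate point 275 mM and top 3.87 mM s⁻¹, needs 54.7 s, so I keep the squared form.

The ladder of rates, reckoned by my rule at each charge, from the top down, is:

ceiling: 2.44 mM s⁻¹

alpha run: 2.20 mM s⁻¹, charge above the crossing

beta run: 1.71 mM s⁻¹, charge above the crossing, last reading below it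

gamma run: 1.12 mM s⁻¹, charge below the crossing

The eta run sits at the top of this ladder, so I reckon it in two passes:

first pass, at the ceiling: 752 mM

with the crossing term: 756 mM, or 82.2 % of the charge

The forecast puts the orders at 0.6 in substrate and 0.83 in free catalyst, calls the gamma comparison alike, leaves 79 % in the eta run, which is less than my figure, and chooses "the catalyst rests as a dimer", saying “That fits a resting dimer”.

The flask gives orders of 0.63 and 0.91, alike, 82.5 % and the catalyst rests as a dimer.

    free catalyst + substrate ⇌ catalyst-substrate complex, settled at all times (3.460 M⁻¹)
    catalyst-substrate complex + substrate ⇌ doubly bound catalyst, settled at all times (47.30 M⁻¹)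
    doubly bound catalyst → product + catalyst-substrate complex (2.410 s⁻¹)
    2 free catalyst ⇌ resting dimer, settled at all times (3370 M⁻¹)

Taking away the pairing of free catalyst into the resting dimer drops the substrate order from 0.63 to 0.35, so the pairing gives the curve its steepness round the charge of the beta run. The eta run stands far above the crossing, where the same pairing makes no difference to its substrate, and its mean rate is 2.33 mM s⁻¹ against a ceiling of 2.44 mM s⁻¹. With the ceiling scaled by the catalyst charge and the same crossing, my rule turns a quarter of the zeta run's substrate into product in 21.4 s, and the zeta run took 22.2 s.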